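**Plan**

- Retrosynthesis: remove the epoxide oxygen (C6–C7), the aroyl group (C4–O) and the isopropyl group (C3–C); trace C3a–H/C4–OH back to a C3a=C4 alkene and the C6 methyl back to an ester; then cut C8–C8a and C5–C6 of the seven-membered ring.
- Enabling feature: in the seven-membered ring the epoxide carbons C6/C7 and the C3a–H/C4–O pair lie 1,4 to each other across C5, so they are the two alkenes of a cyclohepta-1,4-diene. The bond C8–C8a opposite C5, ending at the angular-methyl carbon (an sp2 carbon of a cyclopentene), is the sigma bond that a cis-divinylcyclopropane Cope rearrangement makes.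
- Forward: the five-membered ring is bought as 2-bromo-3-methylcyclopentenone and converted into a 1-methyl-2-vinylcyclopentene ketal. A rhodium vinylcarbenoid cyclopropanates the vinyl group, and the Cope shift closes the seven-membered ring at C8–C8a and creates the quaternary carbon.
- Then: hydroboration (C3a–H, C4–OH), ester to methyl, ketone release, isopropyl addition, acylation (ferutinin), epoxidation.
- Stereochemistry: C8a comes from the chiral dirhodium prolinate catalyst via the transient cyclopropane; C3a, C4, C3 and C6/C7 are each set by reagent approach anti to the angular methyl group.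

Key step: step 4

Numbering: positions follow azulene numbering (C3 carbinol carbon, C3a ring-fusion CH, C4 ester-bearing carbon, C6/C7 epoxide carbons, C8a angular-methyl carbon).
Assumption: the sense of induction of Rh2(S-DOSP)4, dirhodium tetrakis[(S)-N-(4-dodecylphenylsulfonyl)prolinate], is taken by analogy with the aryldiazoacetate/monosubstituted-alkene series; if the opposite sense were found, Rh2(R-DOSP)4 would be used.

**Route**

Step 1
Reactants: 1 2-bromo-3-methylcyclopent-2-en-1-one
Product: 2 6-bromo-7-methyl-1,4-dioxaspiro[4.4]non-6-ene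
Conditions: ethylene glycol, p-TsOH·H2O (cat.), benzene, reflux, Dean–Stark
Reagents that add atoms: ethylene glycol, OCCO
Why: Acid-catalysed ketalisation with azeotropic water removal, which 2-bromo enones undergo without migration of the double bond, masks the carbonyl against the later borane and hydride steps and keeps the diene achiral.

Step 2
Reactants: 2 6-bromo-7-methyl-1,4-dioxaspiro[4.4]non-6-ene; 3 4,4,5,5-tetramethyl-2-vinyl-1,3,2-dioxaborolane
Product: 4 6-ethenyl-7-methyl-1,4-dioxaspiro[4.4]non-6-ene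
Conditions: PdCl2(dppf) (5 mol %), K3PO4, 1,4-dioxane/H2O, 80 °C
Reagents that add atoms: none
Why: Suzuki–Miyaura coupling of the alkenyl bromide with the vinylboronate completes the 1-methyl-2-vinylcyclopentene diene, and no stereocentre is formed.

Step 3
Reactants: 5 methyl but-3-enoate
Product: 6 methyl 2-diazobut-3-enoate
Conditions: p-ABSA, DBU, MeCN, 0 °C; used at once as a cold pentane solution
Reagents that add atoms: p-acetamidobenzenesulfonyl azide (p-ABSA), CC(=O)Nc1ccc(cc1)S(=O)(=O)N=[N+]=[N-]
Why: Regitz diazo transfer to the doubly activated (allylic and alpha to the ester) methylene gives the vinyldiazoacetate, which is kept cold and used directly because it cyclises slowly to a pyrazole.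

Step 4
Reactants: 4 6-ethenyl-7-methyl-1,4-dioxaspiro[4.4]non-6-ene; 6 methyl 2-diazobut-3-enoate
Product: 8 methyl (8aR)-3,3-(ethylenedioxy)-8a-methyl-1,2,3,5,8,8a-hexahydroazulene-6-carboxylate, via cis-divinylcyclopropane ester 7 (not isolated)
Conditions: Rh2(S-DOSP)4 (1 mol %), hexanes, −40 °C, slow addition of 6 (2 equiv); then 60 °C
Reagents that add atoms: none
Why: Loss of N2 from 6 at the dirhodium catalyst gives an electrophilic vinylcarbenoid that cyclopropanates the unhindered monosubstituted vinyl group of 4 with its own vinyl group cis to the cyclopentenyl substituent, and the resulting cis-1,2-divinylcyclopropane 7 undergoes a [3,3]-sigmatropic (Cope) ring expansion in which the cyclopropane bond between the two alkenyl-bearing carbons breaks while C8–C8a forms. The closest known reaction type is the tandem cyclopropanation/Cope rearrangement (formal (4+3) cycloaddition) of vinyldiazoacetates with dienes, which is precedented for 2-methyl-1-vinylcycloalkenes that deliver angular-methyl quaternary carbons. The three-membered ring closes by (2+1) carbene transfer, and the seven-membered ring closes by the concerted suprafacial [3,3] shift through the obligatory boat transition state, the cyclopentene C=C serving as one of the two vinyl groups so that the ring fusion arises directly. The two cyclopropane stereocentres are set by the chiral prolinate ligands of the catalyst and are translated through the boat geometry into C8a (8aR), the only stereocentre of 8. The step needs chemoselectivity for the vinyl group over the tetrasubstituted ring alkene and over C–H insertion, which the steric demand of the donor/acceptor carbenoid should secure, and cis selectivity in the cyclopropanation, which is inherent to these carbenoids; the inward-pointing methyl group at the diene terminus only slows the Cope step, hence the final warming.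

Step 5
Reactants: 8 methyl (8aR)-3,3-(ethylenedioxy)-8a-methyl-1,2,3,5,8,8a-hexahydroazulene-6-carboxylate
Product: 9 methyl (3aS,4S,8aR)-3,3-(ethylenedioxy)-4-hydroxy-8a-methyl-1,2,3,3a,4,5,8,8a-octahydroazulene-6-carboxylate
Conditions: BH3·SMe2 (1.2 equiv), THF, 0 °C to rt; then NaBO3·4H2O, H2O, rt
Reagents that add atoms: sodium perborate, [Na+].[Na+].O[B-]1(O)OO[B-](O)(O)OO1
Why: Hydroboration–oxidation adds H and B syn across C3a=C4 with boron at the less substituted C4 and from the face opposite the C8a methyl group (as in the alpha-face hydroboration of 5-ene steroids), which should set C3a–H and C4–OH cis to each other and trans to the methyl group (trans ring fusion), while the alpha-substituted enoate is too electron-poor and hindered to compete.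

Step 6
Reactants: 9 methyl (3aS,4S,8aR)-3,3-(ethylenedioxy)-4-hydroxy-8a-methyl-1,2,3,3a,4,5,8,8a-octahydroazulene-6-carboxylate
Product: 10 methyl (3aS,4S,8aR)-3,3-(ethylenedioxy)-8a-methyl-4-(triethylsilyloxy)-1,2,3,3a,4,5,8,8a-octahydroazulene-6-carboxylate
Conditions: Et3SiCl, imidazole, DMAP (cat.), DMF, rt
Reagents that add atoms: chlorotriethylsilane, CC[Si](Cl)(CC)CC
Why: Silylation protects the secondary alcohol through the two hydride steps, and the triethylsilyl group is chosen because it falls off together with the ketal in step 9.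

Step 7
Reactants: 10 methyl (3aS,4S,8aR)-3,3-(ethylenedioxy)-8a-methyl-4-(triethylsilyloxy)-1,2,3,3a,4,5,8,8a-octahydroazulene-6-carboxylate
Product: 11 [(3aS,4S,8aR)-3,3-(ethylenedioxy)-8a-methyl-4-(triethylsilyloxy)-1,2,3,3a,4,5,8,8a-octahydroazulen-6-yl]methanol
Conditions: iBu2AlH (2.5 equiv), CH2Cl2, −78 °C; Rochelle salt work-up
Reagents that add atoms: none
Why: 1,2-Reduction of the conjugated ester by iBu2AlH gives the primary allylic alcohol, and the ketal and silyl ether are inert at −78 °C.

Step 8
Reactants: 11 [(3aS,4S,8aR)-3,3-(ethylenedioxy)-8a-methyl-4-(triethylsilyloxy)-1,2,3,3a,4,5,8,8a-octahydroazulen-6-yl]methanol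
Product: 13 (3aS,4S,8aR)-3,3-(ethylenedioxy)-6,8a-dimethyl-4-(triethylsilyloxy)-1,2,3,3a,4,5,8,8a-octahydroazulene, via pyridinium allylic sulfate 12 (not isolated)
Conditions: SO3·pyridine, THF, 0 °C to rt; then LiAlH4, THF, 0 °C to rt
Reagents that add atoms: none
Why: Corey-type deoxygenation, in which hydride displaces the primary allylic sulfate monoester in SN2 fashion, turns CH2OH into the C6 methyl group without allylic transposition.

Step 9
Reactants: 13 (3aS,4S,8aR)-3,3-(ethylenedioxy)-6,8a-dimethyl-4-(triethylsilyloxy)-1,2,3,3a,4,5,8,8a-octahydroazulene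
Product: 14 (3aS,4S,8aR)-4-hydroxy-6,8a-dimethyl-2,3a,4,5,8,8a-hexahydroazulen-3(1H)-one
Conditions: 1 M aq. HCl, THF, rt
Reagents that add atoms: water, O
Why: Mild aqueous acid hydrolysis releases the C3 ketone and cleaves the labile triethylsilyl ether in the same operation, under conditions kept gentle enough to avoid enolisation at C3a or dehydration of the beta-hydroxy ketone.

Step 10
Reactants: 14 (3aS,4S,8aR)-4-hydroxy-6,8a-dimethyl-2,3a,4,5,8,8a-hexahydroazulen-3(1H)-one
Product: 15 (3R,3aS,4S,8aR)-6,8a-dimethyl-3-(propan-2-yl)-1,2,3,3a,4,5,8,8a-octahydroazulene-3,4-diol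
Conditions: iPrMgCl (4 equiv), anhydrous CeCl3 (4 equiv), THF, −78 to 0 °C
Reagents that add atoms: isopropylmagnesium chloride, CC(C)[Mg]Cl
Why: Organocerium (Imamoto) 1,2-addition suppresses enolisation and beta-hydride reduction, and the nucleophile should enter the cyclopentanone from the face of C3a–H, anti to the 1,3-related pseudoaxial C8a methyl group, giving the 3R carbinol with the hydroxyl cis to that methyl group.

Step 11
Reactants: 15 (3R,3aS,4S,8aR)-6,8a-dimethyl-3-(propan-2-yl)-1,2,3,3a,4,5,8,8a-octahydroazulene-3,4-diol; 16 4-acetoxybenzoyl chloride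
Product: 18 ferutinin, (3R,3aS,4S,8aR)-3-hydroxy-6,8a-dimethyl-3-(propan-2-yl)-1,2,3,3a,4,5,8,8a-octahydroazulen-4-yl 4-hydroxybenzoate, via ferutinin O-acetate 17 (not isolated)
Conditions: 16 (1.5 equiv), pyridine, DMAP (cat.), CH2Cl2, 0 °C to rt; then pyrrolidine, 0 °C
Reagents that add atoms: none
Why: DMAP-catalysed acylation should occur only at the secondary C4 hydroxyl (the tertiary one is inert) with retention, and in-flask aminolysis by pyrrolidine removes the far more reactive aryl acetate without touching the hindered benzoate.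

Step 12
Reactants: 18 ferutinin
Product: 19 (3R,3aS,4S,6R,7S,8aR)-6,7-epoxy-3-hydroxy-6,8a-dimethyl-3-(propan-2-yl)decahydroazulen-4-yl 4-hydroxybenzoate
Conditions: mCPBA (1.1 equiv), NaHCO3, CH2Cl2, 0 °C
Reagents that add atoms: mCPBA, OOC(=O)c1cccc(Cl)c1
Why: Prilezhaev epoxidation of the only alkene should occur anti to the axial C8a methyl group, which shields one face of the chair cycloheptene, giving the 6R,7S epoxide, while the electron-poor phenol and the ester are inert under buffered conditions.

**Compound list**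

1 | 2-bromo-3-methylcyclopent-2-en-1-one | CC1=C(Br)C(=O)CC1 | starting material
2 | 6-bromo-7-methyl-1,4-dioxaspiro[4.4]non-6-ene | CC1=C(Br)C2(CC1)OCCO2 | intermediate
3 | 4,4,5,5-tetramethyl-2-vinyl-1,3,2-dioxaborolane | C=CB1OC(C)(C)C(C)(C)O1 | starting material
4 | 6-ethenyl-7-methyl-1,4-dioxaspiro[4.4]non-6-ene | C=CC1=C(C)CCC12OCCO2 | intermediate
5 | methyl but-3-enoate | COC(=O)CC=C | starting material
6 | methyl 2-diazobut-3-enoate | COC(=O)C(=[N+]=[N-])C=C | intermediate
7 | methyl (1S,2S)-1-ethenyl-2-(7-methyl-1,4-dioxaspiro[4.4]non-6-en-6-yl)cyclopropane-1-carboxylate | C=C[C@@]1(C(=O)OC)C[C@H]1C2=C(C)CCC23OCCO3 | intermediate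
8 | methyl (8aR)-3,3-(ethylenedioxy)-8a-methyl-1,2,3,5,8,8a-hexahydroazulene-6-carboxylate | COC(=O)C1=CC[C@@]2(C)CCC3(OCCO3)C2=CC1 | intermediate
9 | methyl (3aS,4S,8aR)-3,3-(ethylenedioxy)-4-hydroxy-8a-methyl-1,2,3,3a,4,5,8,8a-octahydroazulene-6-carboxylate | COC(=O)C1=CC[C@@]2(C)CCC3(OCCO3)[C@@H]2[C@@H](O)C1 | intermediate
10 | methyl (3aS,4S,8aR)-3,3-(ethylenedioxy)-8a-methyl-4-(triethylsilyloxy)-1,2,3,3a,4,5,8,8a-octahydroazulene-6-carboxylate | COC(=O)C1=CC[C@@]2(C)CCC3(OCCO3)[C@@H]2[C@@H](O[Si](CC)(CC)CC)C1 | intermediate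
11 | [(3aS,4S,8aR)-3,3-(ethylenedioxy)-8a-methyl-4-(triethylsilyloxy)-1,2,3,3a,4,5,8,8a-octahydroazulen-6-yl]methanol | OCC1=CC[C@@]2(C)CCC3(OCCO3)[C@@H]2[C@@H](O[Si](CC)(CC)CC)C1 | intermediate
12 | pyridinium [(3aS,4S,8aR)-3,3-(ethylenedioxy)-8a-methyl-4-(triethylsilyloxy)-1,2,3,3a,4,5,8,8a-octahydroazulen-6-yl]methyl sulfate | [O-]S(=O)(=O)OCC1=CC[C@@]2(C)CCC3(OCCO3)[C@@H]2[C@@H](O[Si](CC)(CC)CC)C1.c1cc[nH+]cc1 | intermediate
13 | (3aS,4S,8aR)-3,3-(ethylenedioxy)-6,8a-dimethyl-4-(triethylsilyloxy)-1,2,3,3a,4,5,8,8a-octahydroazulene | CC1=CC[C@@]2(C)CCC3(OCCO3)[C@@H]2[C@@H](O[Si](CC)(CC)CC)C1 | intermediate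
14 | (3aS,4S,8aR)-4-hydroxy-6,8a-dimethyl-2,3a,4,5,8,8a-hexahydroazulen-3(1H)-one | CC1=CC[C@@]2(C)CCC(=O)[C@@H]2[C@@H](O)C1 | intermediate
15 | (3R,3aS,4S,8aR)-6,8a-dimethyl-3-(propan-2-yl)-1,2,3,3a,4,5,8,8a-octahydroazulene-3,4-diol | CC(C)[C@]1(O)CC[C@]2(C)CC=C(C)C[C@H](O)[C@H]21 | intermediate
16 | 4-acetoxybenzoyl chloride | CC(=O)Oc1ccc(cc1)C(Cl)=O | starting material
17 | ferutinin O-acetate, (3R,3aS,4S,8aR)-3-hydroxy-6,8a-dimethyl-3-(propan-2-yl)-1,2,3,3a,4,5,8,8a-octahydroazulen-4-yl 4-acetoxybenzoate | CC(C)[C@]1(O)CC[C@]2(C)CC=C(C)C[C@H](OC(=O)c3ccc(OC(C)=O)cc3)[C@H]21 | intermediate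
18 | ferutinin, (3R,3aS,4S,8aR)-3-hydroxy-6,8a-dimethyl-3-(propan-2-yl)-1,2,3,3a,4,5,8,8a-octahydroazulen-4-yl 4-hydroxybenzoate | CC(C)[C@]1(O)CC[C@]2(C)CC=C(C)C[C@H](OC(=O)c3ccc(O)cc3)[C@H]21 | intermediate
19 | (3R,3aS,4S,6R,7S,8aR)-6,7-epoxy-3-hydroxy-6,8a-dimethyl-3-(propan-2-yl)decahydroazulen-4-yl 4-hydroxybenzoate | CC(C)[C@]1(O)CC[C@]2(C)C[C@@H]3O[C@]3(C)C[C@H](OC(=O)c3ccc(O)cc3)[C@H]21 | target

**Step count and risks**

Total step count: 12. Longest linear sequence: 11 steps (1 to 19 through steps 1, 2 and 4–12; step 3 prepares the diazo partner).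

Steps most likely to fail:

Step 5. The conjugated ester may compete for borane and give over-reduced material, and a second alkene in the molecule makes incomplete face selectivity hard to correct. Fallback, from 8 back to 19: the ester is dealt with first and C6=C7 is converted into the epoxide that the target needs before borane is used. Reduction of 8 with iBu2AlH gives the dienyl alcohol F1. SO3·pyridine then LiAlH4, by way of the pyridinium sulfate F2, gives the 6-methyl diene F3. mCPBA (1 equiv, NaHCO3, −20 °C) should epoxidise the electron-richer C6=C7 alkene anti to the C8a methyl group to give the epoxide F4, because the C3a=C4 alkene is deactivated by the allylic ketal and flanked by two fully substituted carbons. BH3·SMe2 then NaBO3·4H2O now has a single alkene to address and gives the epoxy alcohol F5. Pyridinium p-toluenesulfonate in wet acetone at room temperature removes the ketal to give the epoxy hydroxy ketone F6, and iPrMgCl/CeCl3 gives the epoxy diol F7. Acylation with 16 followed by pyrrolidine, by way of the target's O-acetate F8, gives 19 directly.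

Step 4. Enantio-induction by the catalyst may be insufficient, or 6 may be lost to pyrazole formation before carbene transfer at the low temperature that selectivity requires. Fallback, from 4 back to 8: stereocontrol is moved from the catalyst to a covalently bound auxiliary, so that a robust achiral catalyst can be used at room temperature and the stereoisomers separated. (S)-Pantolactone is acylated with but-3-enoyl chloride (pyridine, CH2Cl2) to the pantolactonyl butenoate F9, and diazo transfer (p-ABSA, DBU) gives the pantolactonyl vinyldiazoacetate F10. Dirhodium tetraoctanoate, Rh2(O2CC7H15)4, in pentane with 4 gives, by way of the pantolactonyl divinylcyclopropane F11, the pantolactonyl cycloadduct F12, whose diastereomers should be separable by crystallisation or chromatography. NaOMe in MeOH transesterifies F12 to 8 with recovery of the auxiliary; if the (S)-auxiliary were to favour the wrong cyclopropane face, (R)-pantolactone would be used instead.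

Step 10. The hindered beta-hydroxy ketone may enolise, or the secondary Grignard reagent may reduce it by beta-hydride transfer, instead of adding. Fallback, from 14 back to 15: isopropenylmagnesium bromide with CeCl3, an sp2 nucleophile that cannot deliver a beta-hydride and is less hindered, adds to give the isopropenyl diol F13. H2 with RhCl(PPh3)3 in benzene then saturates the 1,1-disubstituted alkene selectively over the trisubstituted ring alkene to give 15.

**Further compounds**

F1 | step 5 | [(8aR)-3,3-(ethylenedioxy)-8a-methyl-1,2,3,5,8,8a-hexahydroazulen-6-yl]methanol | OCC1=CC[C@@]2(C)CCC3(OCCO3)C2=CC1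
F2 | step 5 | pyridinium [(8aR)-3,3-(ethylenedioxy)-8a-methyl-1,2,3,5,8,8a-hexahydroazulen-6-yl]methyl sulfate | [O-]S(=O)(=O)OCC1=CC[C@@]2(C)CCC3(OCCO3)C2=CC1.c1cc[nH+]cc1
F3 | step 5 | (8aR)-3,3-(ethylenedioxy)-6,8a-dimethyl-1,2,3,5,8,8a-hexahydroazulene | CC1=CC[C@@]2(C)CCC3(OCCO3)C2=CC1
F4 | step 5 | (6R,7S,8aR)-6,7-epoxy-3,3-(ethylenedioxy)-6,8a-dimethyl-1,2,3,5,6,7,8,8a-octahydroazulene | O1CCOC12CC[C@]3(C)C[C@@H]4O[C@]4(C)CC=C23
F5 | step 5 | (3aS,4S,6R,7S,8aR)-6,7-epoxy-3,3-(ethylenedioxy)-6,8a-dimethyldecahydroazulen-4-ol | O1CCOC12CC[C@]3(C)C[C@@H]4O[C@]4(C)C[C@H](O)[C@@H]23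
F6 | step 5 | (3aS,4S,6R,7S,8aR)-6,7-epoxy-4-hydroxy-6,8a-dimethyloctahydroazulen-3(2H)-one | O=C1CC[C@]2(C)C[C@@H]3O[C@]3(C)C[C@H](O)[C@@H]12
F7 | step 5 | (3R,3aS,4S,6R,7S,8aR)-6,7-epoxy-6,8a-dimethyl-3-(propan-2-yl)decahydroazulene-3,4-diol | CC(C)[C@]1(O)CC[C@]2(C)C[C@@H]3O[C@]3(C)C[C@H](O)[C@H]21
F8 | step 5 | (3R,3aS,4S,6R,7S,8aR)-6,7-epoxy-3-hydroxy-6,8a-dimethyl-3-(propan-2-yl)decahydroazulen-4-yl 4-acetoxybenzoate | CC(C)[C@]1(O)CC[C@]2(C)C[C@@H]3O[C@]3(C)C[C@H](OC(=O)c3ccc(OC(C)=O)cc3)[C@H]21
F9 | step 4 | (3S)-4,4-dimethyl-2-oxooxolan-3-yl but-3-enoate | C=CCC(=O)O[C@@H]1C(=O)OCC1(C)C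
F10 | step 4 | (3S)-4,4-dimethyl-2-oxooxolan-3-yl 2-diazobut-3-enoate | C=CC(=[N+]=[N-])C(=O)O[C@@H]1C(=O)OCC1(C)C
F11 | step 4 | (3S)-4,4-dimethyl-2-oxooxolan-3-yl (1S,2S)-1-ethenyl-2-(7-methyl-1,4-dioxaspiro[4.4]non-6-en-6-yl)cyclopropane-1-carboxylate | C=C[C@@]1(C(=O)O[C@@H]2C(=O)OCC2(C)C)C[C@H]1C3=C(C)CCC34OCCO4
F12 | step 4 | (3S)-4,4-dimethyl-2-oxooxolan-3-yl (8aR)-3,3-(ethylenedioxy)-8a-methyl-1,2,3,5,8,8a-hexahydroazulene-6-carboxylate | O=C(O[C@@H]1C(=O)OCC1(C)C)C2=CC[C@@]3(C)CCC4(OCCO4)C3=CC2
F13 | step 10 | (3S,3aS,4S,8aR)-6,8a-dimethyl-3-(prop-1-en-2-yl)-1,2,3,3a,4,5,8,8a-octahydroazulene-3,4-diol | CC(=C)[C@]1(O)CC[C@]2(C)CC=C(C)C[C@H](O)[C@H]21
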